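**Retrosynthetic overview**
1. Target 32 ⇐ enoate 31 by OH-directed hydrogenation (sets C16 last) ⇐ pentacycle 27 by ester dehydrogenation.
2. 27 ⇐ azocine-fused 3H-indole 25 by a transannular ester-enolate/indolenine Mannich reaction (C2–C16 bond; closes the cyclohexane and the bicyclo[4.2.2] core, sets C2), with N1 capped as CO2Me in the same flask.
3. 25 ⇐ 22 by N4–C5 alkylation (azocane); 22 ⇐ imidoyl chloride 12 + vinylpyrrolidine 20 by B-alkyl Suzuki coupling (C2–C18; fragment union).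
4. 12 (carries C7) from indole via a Pd-catalysed asymmetric Claisen rearrangement; 20 (carries C15, C20) via yeast reduction and an anti-selective dianion Michael addition.
5. Ring order: indole and pyrrolidine rings first, then the 3H-indole C2 side chain (union), then the azocane, then the cyclohexane (Mannich).

Assumption: the t-BuPHOX antipode used in step 4 is the one that gives (S)-6 (to be confirmed by rotation/HPLC); polycycles are named with biogenetic numbering (N1, C2, C7 = indoline C3, C6–C5–N4, N4–C3–C14–C15–C20, bridges C18–C19 and C16–C17), in which the target is 2R,7S,15S,16R,20R.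

**Fragment A**

Step 1
Reactants: 1 indole
Product: 2 2,2,2-trichloro-1-(1H-indol-3-yl)ethan-1-one
Conditions: Cl3CCOCl, pyridine, 1,4-dioxane, rt
Reagents that add atoms: trichloroacetyl chloride, ClC(=O)C(Cl)(Cl)Cl
Why: Friedel–Crafts-type C3 acylation of indole by a very electrophilic acid chloride; no stereocenter.

Step 2
Reactants: 2 2,2,2-trichloro-1-(1H-indol-3-yl)ethan-1-one
Product: 3 methyl 1H-indole-3-carboxylate
Conditions: KOH (cat.), MeOH, reflux
Reagents that add atoms: methanol, CO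
Why: Haloform-type acyl substitution in which trichloromethanide is the leaving group.

Step 3
Reactants: 3 methyl 1H-indole-3-carboxylate
Product: 5 methyl 2-(allyloxy)-1H-indole-3-carboxylate, via 3-chloroindolenine 4 (not isolated)
Conditions: NCS, 1,4-dimethylpiperazine, CH2Cl2, 0 °C; then allyl alcohol, Cl3CCO2H (cat.), rt
Reagents that add atoms: allyl alcohol, C=CCO
Why: Oxidative 2-alkoxylation of an indole: chlorination to the 3-chloroindolenine, then acid-catalysed addition of the alcohol at C2 and loss of HCl.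

Step 4
Reactants: 5 methyl 2-(allyloxy)-1H-indole-3-carboxylate
Product: 6 methyl (S)-3-allyl-2-oxoindoline-3-carboxylate
Conditions: [Pd(t-BuPHOX)(MeCN)2](SbF6)2 (10 mol %), CH2Cl2, 0 °C
Reagents that add atoms: none
Why: Catalytic enantioselective Meerwein–Eschenmoser Claisen rearrangement; the chiral Pd(II) complex chelates the β-amido ester and fixes the face that receives the allyl terminus, setting quaternary C7 as S.

Step 5
Reactants: 6 methyl (S)-3-allyl-2-oxoindoline-3-carboxylate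
Product: 9 (S)-4,5-dihydro-2H-spiro[furan-3,3'-indoline]-2,2'-dione, via aldehyde 7 (not isolated), via hydroxy ester 8 (not isolated)
Conditions: O3, CH2Cl2/MeOH, −78 °C; NaBH4, −78 → 0 °C; 1 M HCl work-up
Reagents that add atoms: ozone, O=[O+][O-]
Why: Ozonolysis and reductive work-up give the γ-hydroxy ester, which lactonises onto the adjacent quaternary ester (Thorpe–Ingold); C7 is untouched.

Step 6
Reactants: 9 (S)-4,5-dihydro-2H-spiro[furan-3,3'-indoline]-2,2'-dione
Product: 11 methyl (S)-3-(2-chloroethyl)-2-oxoindoline-3-carboxylate, via acyl chloride 10 (not isolated)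
Conditions: SOCl2, ZnCl2 (5 mol %), 60 °C; evaporate; MeOH, pyridine, CH2Cl2, 0 °C
Reagents that add atoms: thionyl chloride, ClS(Cl)=O; methanol, CO
Why: Lewis-acid-assisted SN2 opening of the γ-lactone by chloride at the primary carbon gives the ω-chloro acyl chloride, which methanol converts back to the methyl ester.

Step 7
Reactants: 11 methyl (S)-3-(2-chloroethyl)-2-oxoindoline-3-carboxylate
Product: 12 methyl (R)-2-chloro-3-(2-chloroethyl)-3H-indole-3-carboxylate
Conditions: POCl3, PhNEt2, toluene, 90 °C (used crude)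
Reagents that add atoms: phosphoryl chloride, ClP(Cl)(Cl)=O
Why: Lactam-to-imidoyl-chloride conversion (Vilsmeier-type activation); the quaternary C3 blocks aromatisation, and the descriptor changes only because of CIP priorities.

**Fragment B**

Step 8
Reactants: 13 ethyl N-(tert-butoxycarbonyl)-N-(3-ethoxy-3-oxopropyl)glycinate
Product: 14 1-tert-butyl 2-ethyl 3-oxopyrrolidine-1,2-dicarboxylate (racemic)
Conditions: KOtBu, toluene, 0 °C; AcOH
Reagents that add atoms: none
Why: Kinetic Dieckmann condensation; the more acidic glycine CH2 attacks the propanoate ester to give the 3-oxo-2-carboxylate.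

Step 9
Reactants: 14 1-tert-butyl 2-ethyl 3-oxopyrrolidine-1,2-dicarboxylate
Product: 15 1-tert-butyl 2-ethyl (2R,3S)-3-hydroxypyrrolidine-1,2-dicarboxylate
Conditions: baker's yeast, sucrose, H2O, 30 °C
Reagents that add atoms: none
Why: Enzymatic ketone reduction with dynamic kinetic resolution of the racemising β-keto ester gives the cis (2R,3S) alcohol, which fixes C15 as S.

Step 10
Reactants: 15 1-tert-butyl 2-ethyl (2R,3S)-3-hydroxypyrrolidine-1,2-dicarboxylate
Product: 16 1-tert-butyl 2-ethyl (2R,3S)-2-(3-tert-butoxy-3-oxopropyl)-3-hydroxypyrrolidine-1,2-dicarboxylate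
Conditions: LDA (2.3 equiv), THF, −78 → −40 °C; tert-butyl acrylate, −78 °C; AcOH
Reagents that add atoms: tert-butyl acrylate, C=CC(=O)OC(C)(C)C
Why: Fráter–Seebach-type Michael addition of the alkoxide/enolate dianion; the acceptor adds anti to the C3 lithium alkoxide, so the new arm is trans and the ester cis to OH, which sets C20.

Step 11
Reactants: 16 1-tert-butyl 2-ethyl (2R,3S)-2-(3-tert-butoxy-3-oxopropyl)-3-hydroxypyrrolidine-1,2-dicarboxylate
Product: 17 1-tert-butyl 2-ethyl (2R,3S)-2-(3-tert-butoxy-3-oxopropyl)-3-[(tert-butyldimethylsilyl)oxy]pyrrolidine-1,2-dicarboxylate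
Conditions: TBSOTf, 2,6-lutidine, CH2Cl2, −40 → 0 °C
Reagents that add atoms: tert-butyldimethylsilyl triflate, CC(C)(C)[Si](C)(C)OS(=O)(=O)C(F)(F)F
Why: O-silylation of the hindered secondary alcohol; at low temperature the N-Boc group is not attacked.

Step 12
Reactants: 17 1-tert-butyl 2-ethyl (2R,3S)-2-(3-tert-butoxy-3-oxopropyl)-3-[(tert-butyldimethylsilyl)oxy]pyrrolidine-1,2-dicarboxylate
Product: 18 tert-butyl (2S,3S)-2-(3-tert-butoxy-3-oxopropyl)-3-[(tert-butyldimethylsilyl)oxy]-2-(hydroxymethyl)pyrrolidine-1-carboxylate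
Conditions: LiBH4, MeOH (1 equiv), THF, 0 °C → rt
Reagents that add atoms: none
Why: Chemoselective hydride reduction of the ethyl ester; tert-butyl ester and carbamate are much slower (descriptor change is CIP only).

Step 13
Reactants: 18 tert-butyl (2S,3S)-2-(3-tert-butoxy-3-oxopropyl)-3-[(tert-butyldimethylsilyl)oxy]-2-(hydroxymethyl)pyrrolidine-1-carboxylate
Product: 19 tert-butyl (2R,3S)-2-(3-tert-butoxy-3-oxopropyl)-3-[(tert-butyldimethylsilyl)oxy]-2-formylpyrrolidine-1-carboxylate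
Conditions: Dess–Martin periodinane, NaHCO3, CH2Cl2, rt
Reagents that add atoms: none
Why: Mild oxidation to a non-enolisable α-quaternary aldehyde, so no epimerisation is possible.

Step 14
Reactants: 19 tert-butyl (2R,3S)-2-(3-tert-butoxy-3-oxopropyl)-3-[(tert-butyldimethylsilyl)oxy]-2-formylpyrrolidine-1-carboxylate
Product: 20 tert-butyl (2S,3S)-2-(3-tert-butoxy-3-oxopropyl)-3-[(tert-butyldimethylsilyl)oxy]-2-vinylpyrrolidine-1-carboxylate
Conditions: Ph3PCH3Br, KHMDS, THF, 0 °C → rt
Reagents that add atoms: methyltriphenylphosphonium bromide, C[P+](c1ccccc1)(c1ccccc1)c1ccccc1.[Br-]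
Why: Wittig methylenation with the small unstabilised ylide, which tolerates the hindered aldehyde.

**Union and end game**

Step 15
Reactants: 20 tert-butyl (2S,3S)-2-(3-tert-butoxy-3-oxopropyl)-3-[(tert-butyldimethylsilyl)oxy]-2-vinylpyrrolidine-1-carboxylate; 12 methyl (R)-2-chloro-3-(2-chloroethyl)-3H-indole-3-carboxylate
Product: 22 methyl (S)-2-{2-[(2R,3S)-1-Boc-2-(3-tert-butoxy-3-oxopropyl)-3-(TBSO)pyrrolidin-2-yl]ethyl}-3-(2-chloroethyl)-3H-indole-3-carboxylate, via alkylborane 21 (not isolated)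
Conditions: 9-BBN, THF, rt → 45 °C; then 12, Pd(dppf)Cl2 (5 mol %), AsPh3, K3PO4 (3 M aq.), DMF/THF, rt → 45 °C
Reagents that add atoms: none
Why: Anti-Markovnikov hydroboration then B-alkyl Suzuki–Miyaura coupling at the imidoyl C–Cl bond (the primary alkyl chloride is inert to Pd/dppf); this gives the 2-alkyl-3H-indole directly with no stereocenter touched.

Step 16
Reactants: 22 methyl (S)-2-{2-[(2R,3S)-1-Boc-2-(3-tert-butoxy-3-oxopropyl)-3-(TBSO)pyrrolidin-2-yl]ethyl}-3-(2-chloroethyl)-3H-indole-3-carboxylate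
Product: 25 azocine-fused 3H-indole (7S,15S,20R) with C2–C18–C19–C20–N4–C5–C6–C7 eight-membered ring; N4–C20 shared with the C15-OTBS pyrrolidine; C20-CH2CH2CO2tBu; C7-CO2Me, via silyl carbamate 23 (not isolated), via secondary amine 24 (not isolated)
Conditions: TBSOTf, 2,6-lutidine, CH2Cl2, 0 °C → rt; MeOH; then K2CO3, NaI (0.2 equiv), MeCN (3 mM), 70 °C
Reagents that add atoms: none
Why: N-Boc is cleaved through the silyl carbamate while the tert-butyl ester (which, unlike a methyl ester, does not lactamise onto the freed amine) and TBS ether survive; the amine then closes the azocane by 8-exo-tet SN2 on the in situ iodide under high dilution, helped by two quaternary centres and the sp2 C2.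

Step 17
Reactants: 25 azocine-fused 3H-indole (7S,15S,20R)
Product: 27 N1-methoxycarbonyl pentacycle with bicyclo[4.2.2] core and C16-CO2tBu (2R,7S,15S,20R; C16 epimer mixture), via NH Mannich adduct 26 (not isolated)
Conditions: LDA (1.2 equiv), THF, −78 → −30 °C; ClCO2Me, −78 → 0 °C
Reagents that add atoms: methyl chloroformate, COC(Cl)=O
Why: The only enolisable ester gives a lithium enolate that adds across the eight-membered ring to the indolenine C=N (transannular intramolecular Mannich, 6-exo); tethered through C20 it can reach C2 only from the face bearing C6, so C2 is set as R by C7 and C20, and the lithium anilide is capped as the carbamate (the C16 mixture is erased in step 18).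

Step 18
Reactants: 27 N1-methoxycarbonyl pentacycle (C16 epimer mixture)
Product: 29 16,17-didehydro tert-butyl ester (2R,7S,15S,20R), via sulfilimine adduct 28 (not isolated)
Conditions: LDA, THF, −78 → −40 °C; PhS(Cl)=N-t-Bu, −78 °C → rt
Reagents that add atoms: none
Why: Mukaiyama dehydrogenation: the ester enolate is sulfenylated at C16 and the sulfilimine undergoes syn-elimination with a C17 hydrogen (C2 has none), giving the C16=C17 enoate.

Step 19
Reactants: 29 16,17-didehydro tert-butyl ester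
Product: 31 16,17-didehydro target (methyl enoate with free C15-OH; 2R,7S,15S,20R), via hydroxy acid 30 (not isolated)
Conditions: TFA/H2O 9:1, rt; evaporate; TMSCHN2, MeOH/toluene, 0 °C
Reagents that add atoms: (trimethylsilyl)diazomethane, C[Si](C)(C)C=[N+]=[N-]
Why: Acidolysis removes the tert-butyl ester and the TBS ether; TMS-diazomethane then methylates only the carboxylic acid.

Step 20
Reactants: 31 16,17-didehydro target
Product: 32 target (2R,7S,15S,16R,20R)
Conditions: H2 (1 atm), [Ir(cod)(PCy3)(py)]PF6 (10 mol %), CH2Cl2, rt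
Reagents that add atoms: none
Why: Hydroxyl-directed hydrogenation (Crabtree): iridium bound to the C15-OH, which lies on the C18–C19 side of the cage, delivers H2 to that face of C16=C17 (the other face is screened by the C6 methylene), placing H at C16 away from the C7 bridge and giving 16R.

**Compound list**
1 | indole | c1ccc2[nH]ccc2c1 | starting material
2 | 2,2,2-trichloro-1-(1H-indol-3-yl)ethan-1-one | O=C(c1c[nH]c2ccccc12)C(Cl)(Cl)Cl | intermediate
3 | methyl 1H-indole-3-carboxylate | COC(=O)c1c[nH]c2ccccc12 | intermediate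
4 | methyl 3-chloro-3H-indole-3-carboxylate (racemic) | COC(=O)C1(Cl)C=Nc2ccccc12 | intermediate (not isolated)
5 | methyl 2-(allyloxy)-1H-indole-3-carboxylate | COC(=O)c1c(OCC=C)[nH]c2ccccc12 | intermediate
6 | methyl (S)-3-allyl-2-oxoindoline-3-carboxylate | O=C1Nc2ccccc2[C@@]1(C(=O)OC)CC=C | intermediate
7 | methyl (S)-2-oxo-3-(2-oxoethyl)indoline-3-carboxylate | O=C1Nc2ccccc2[C@@]1(C(=O)OC)CC=O | intermediate (not isolated)
8 | methyl (S)-3-(2-hydroxyethyl)-2-oxoindoline-3-carboxylate | O=C1Nc2ccccc2[C@@]1(C(=O)OC)CCO | intermediate (not isolated)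
9 | (S)-4,5-dihydro-2H-spiro[furan-3,3'-indoline]-2,2'-dione | O=C1Nc2ccccc2[C@]13C(=O)OCC3 | intermediate
10 | (S)-3-(2-chloroethyl)-2-oxoindoline-3-carbonyl chloride | O=C1Nc2ccccc2[C@@]1(C(=O)Cl)CCCl | intermediate (not isolated)
11 | methyl (S)-3-(2-chloroethyl)-2-oxoindoline-3-carboxylate | O=C1Nc2ccccc2[C@@]1(C(=O)OC)CCCl | intermediate
12 | methyl (R)-2-chloro-3-(2-chloroethyl)-3H-indole-3-carboxylate | ClC1=Nc2ccccc2[C@@]1(C(=O)OC)CCCl | intermediate
13 | ethyl N-(tert-butoxycarbonyl)-N-(3-ethoxy-3-oxopropyl)glycinate | CCOC(=O)CCN(CC(=O)OCC)C(=O)OC(C)(C)C | starting material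
14 | 1-tert-butyl 2-ethyl 3-oxopyrrolidine-1,2-dicarboxylate (racemic) | CCOC(=O)C1N(C(=O)OC(C)(C)C)CCC1=O | intermediate
15 | 1-tert-butyl 2-ethyl (2R,3S)-3-hydroxypyrrolidine-1,2-dicarboxylate | CCOC(=O)[C@H]1[C@@H](O)CCN1C(=O)OC(C)(C)C | intermediate
16 | 1-tert-butyl 2-ethyl (2R,3S)-2-(3-tert-butoxy-3-oxopropyl)-3-hydroxypyrrolidine-1,2-dicarboxylate | CC(C)(C)OC(=O)CC[C@@]1([C@@H](O)CCN1C(=O)OC(C)(C)C)C(=O)OCC | intermediate
17 | TBS ether of 16 (2R,3S) | CC(C)(C)OC(=O)CC[C@@]1([C@@H](O[Si](C)(C)C(C)(C)C)CCN1C(=O)OC(C)(C)C)C(=O)OCC | intermediate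
18 | tert-butyl (2S,3S)-2-(3-tert-butoxy-3-oxopropyl)-3-(TBSO)-2-(hydroxymethyl)pyrrolidine-1-carboxylate | CC(C)(C)OC(=O)CC[C@@]1([C@@H](O[Si](C)(C)C(C)(C)C)CCN1C(=O)OC(C)(C)C)CO | intermediate
19 | tert-butyl (2R,3S)-2-(3-tert-butoxy-3-oxopropyl)-3-(TBSO)-2-formylpyrrolidine-1-carboxylate | CC(C)(C)OC(=O)CC[C@@]1([C@@H](O[Si](C)(C)C(C)(C)C)CCN1C(=O)OC(C)(C)C)C=O | intermediate
20 | tert-butyl (2S,3S)-2-(3-tert-butoxy-3-oxopropyl)-3-(TBSO)-2-vinylpyrrolidine-1-carboxylate | CC(C)(C)OC(=O)CC[C@@]1([C@@H](O[Si](C)(C)C(C)(C)C)CCN1C(=O)OC(C)(C)C)C=C | intermediate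
21 | B-alkyl-9-BBN from 20 (boron on the terminal carbon) | CC(C)(C)OC(=O)CC[C@@]1([C@@H](O[Si](C)(C)C(C)(C)C)CCN1C(=O)OC(C)(C)C)CCB1C2CCCC1CCC2 | intermediate (not isolated)
22 | methyl (S)-2-{2-[(2R,3S)-1-Boc-2-(3-tert-butoxy-3-oxopropyl)-3-(TBSO)pyrrolidin-2-yl]ethyl}-3-(2-chloroethyl)-3H-indole-3-carboxylate | CC(C)(C)OC(=O)CC[C@@]1([C@@H](O[Si](C)(C)C(C)(C)C)CCN1C(=O)OC(C)(C)C)CCC1=Nc2ccccc2[C@@]1(C(=O)OC)CCCl | intermediate
23 | N-(TBS-oxycarbonyl) analogue of 22 (silyl carbamate) | CC(C)(C)OC(=O)CC[C@@]1([C@@H](O[Si](C)(C)C(C)(C)C)CCN1C(=O)O[Si](C)(C)C(C)(C)C)CCC1=Nc2ccccc2[C@@]1(C(=O)OC)CCCl | intermediate (not isolated)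
24 | N-H pyrrolidine analogue of 22 (secondary amine) | CC(C)(C)OC(=O)CC[C@@]1([C@@H](O[Si](C)(C)C(C)(C)C)CCN1)CCC1=Nc2ccccc2[C@@]1(C(=O)OC)CCCl | intermediate (not isolated)
25 | azocine-fused 3H-indole (7S,15S,20R); C20-CH2CH2CO2tBu, C15-OTBS, C7-CO2Me | CC(C)(C)OC(=O)CC[C@@]23CCC4=Nc1ccccc1[C@@]4(C(=O)OC)CCN2CC[C@@H]3O[Si](C)(C)C(C)(C)C | intermediate
26 | N1-H Mannich adduct (2R,7S,15S,20R; C16 mixture) | CC(C)(C)OC(=O)C1C[C@@]23CC[C@@]14Nc1ccccc1[C@@]4(C(=O)OC)CCN2CC[C@@H]3O[Si](C)(C)C(C)(C)C | intermediate (not isolated)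
27 | N1-CO2Me pentacycle, C16-CO2tBu, C15-OTBS (2R,7S,15S,20R; C16 mixture) | CC(C)(C)OC(=O)C1C[C@@]23CC[C@@]14N(C(=O)OC)c1ccccc1[C@@]4(C(=O)OC)CCN2CC[C@@H]3O[Si](C)(C)C(C)(C)C | intermediate
28 | C16 S-phenyl-N-tert-butylsulfilimine adduct of 27 | CC(C)(C)OC(=O)C1(S(=NC(C)(C)C)c5ccccc5)C[C@@]23CC[C@@]14N(C(=O)OC)c1ccccc1[C@@]4(C(=O)OC)CCN2CC[C@@H]3O[Si](C)(C)C(C)(C)C | intermediate (not isolated)
29 | 16,17-didehydro tert-butyl ester, C15-OTBS (2R,7S,15S,20R) | CC(C)(C)OC(=O)C1=C[C@@]23CC[C@@]14N(C(=O)OC)c1ccccc1[C@@]4(C(=O)OC)CCN2CC[C@@H]3O[Si](C)(C)C(C)(C)C | intermediate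
30 | 16,17-didehydro C16 carboxylic acid, C15-OH | OC(=O)C1=C[C@@]23CC[C@@]14N(C(=O)OC)c1ccccc1[C@@]4(C(=O)OC)CCN2CC[C@@H]3O | intermediate (not isolated)
31 | 16,17-didehydro target (methyl enoate, C15-OH) | COC(=O)C1=C[C@@]23CC[C@@]14N(C(=O)OC)c1ccccc1[C@@]4(C(=O)OC)CCN2CC[C@@H]3O | intermediate
32 | target CNP0144467.1 (2R,7S,15S,16R,20R) | COC(=O)[C@@H]1C[C@@]23CC[C@@]14N(C(=O)OC)c1ccccc1[C@@]4(C(=O)OC)CCN2CC[C@@H]3O | target

**Totals**
Total step count: 20. Longest linear sequence: 13 (steps 1–7 then 15–20; the branch of steps 8–14 then 15–20 is equally long).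

**Three steps most likely to fail**

Step 16 (azocane closure). An eight-membered SN2 ring closure is slow, and the free amine can rest as an unproductive aminal with the indolenine or attack the labile C7 ester. Fallback, closing the ring by iminium reduction instead of alkylation: it sets out from 6 (with borane 21) and returns at 25. POCl3/PhNEt2 on 6 gives methyl (R)-3-allyl-2-chloro-3H-indole-3-carboxylate F1; B-alkyl Suzuki coupling of F1 with 21 gives the allyl 3H-indole F2; TBSOTf/2,6-lutidine then MeOH frees the secondary amine F3; ozonolysis of F3 as its triflate salt (O3, CH2Cl2/MeOH, −78 °C; Me2S) gives the amino aldehyde F4; NaBH(OAc)3/NaOAc in dilute 1,2-dichloroethane then closes the ring reductively to 25.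

Step 17 (transannular Mannich). LDA may deprotonate C18 next to the C=N instead of the ester, and the ketimine is flanked by a quaternary carbon. Fallback, an N-acyliminium Mukaiyama–Mannich instead of a lithium enolate addition: it sets out from 25 and returns at 27. ClCO2Me/NaHCO3 in MeOH at 0 °C gives the 2-methoxy N1-methoxycarbonyl indoline (N,O-acetal) F5; LDA/TMSCl in THF at −78 °C gives the tert-butyl trimethylsilyl ketene acetal F6; TMSOTf (1.2 equiv) in CH2Cl2 at −78 °C ionises the N,O-acetal and the ketene acetal captures the N-acyliminium ion across the ring to give 27.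

Step 18 (dehydrogenation). The C16 enolate of 27 is hindered (next to quaternary C2), and sulfenylation/elimination may stall. Fallback, setting C16 by kinetic protonation instead of dehydrogenation/hydrogenation: it sets out from 27 and returns at 32. LDA or KHMDS in THF at −78 °C followed by a cold quench with 2,6-di-tert-butyl-4-methylphenol protonates the enolate from the face away from the C6/C7 bridge and gives the (16R) tert-butyl ester F7 (residual 16-epimer is separated and recycled); TFA/H2O gives the saturated hydroxy acid F8, and TMSCHN2 methylates it to 32, bypassing 29–31.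

Further compounds
F1 | step 16 | methyl (R)-3-allyl-2-chloro-3H-indole-3-carboxylate | ClC1=Nc2ccccc2[C@@]1(C(=O)OC)CC=C
F2 | step 16 | 3-allyl analogue of 22 (N-Boc, allyl in place of 2-chloroethyl) | CC(C)(C)OC(=O)CC[C@@]1([C@@H](O[Si](C)(C)C(C)(C)C)CCN1C(=O)OC(C)(C)C)CCC1=Nc2ccccc2[C@@]1(C(=O)OC)CC=C
F3 | step 16 | N-H pyrrolidine derived from F2 | CC(C)(C)OC(=O)CC[C@@]1([C@@H](O[Si](C)(C)C(C)(C)C)CCN1)CCC1=Nc2ccccc2[C@@]1(C(=O)OC)CC=C
F4 | step 16 | amino aldehyde (3-(2-oxoethyl) analogue of F3) | CC(C)(C)OC(=O)CC[C@@]1([C@@H](O[Si](C)(C)C(C)(C)C)CCN1)CCC1=Nc2ccccc2[C@@]1(C(=O)OC)CC=O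
F5 | step 17 | 2-methoxy N1-methoxycarbonyl indoline (N,O-acetal) from 25 | CC(C)(C)OC(=O)CC[C@@]23CCC4(OC)N(C(=O)OC)c1ccccc1[C@@]4(C(=O)OC)CCN2CC[C@@H]3O[Si](C)(C)C(C)(C)C
F6 | step 17 | tert-butyl trimethylsilyl ketene acetal of F5 | CC(C)(C)OC(O[Si](C)(C)C)=CC[C@@]23CCC4(OC)N(C(=O)OC)c1ccccc1[C@@]4(C(=O)OC)CCN2CC[C@@H]3O[Si](C)(C)C(C)(C)C
F7 | step 18 | (16R) tert-butyl ester, C15-OTBS (single C16 epimer of 27) | CC(C)(C)OC(=O)[C@@H]1C[C@@]23CC[C@@]14N(C(=O)OC)c1ccccc1[C@@]4(C(=O)OC)CCN2CC[C@@H]3O[Si](C)(C)C(C)(C)C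
F8 | step 18 | (16R) C16 carboxylic acid, C15-OH | OC(=O)[C@@H]1C[C@@]23CC[C@@]14N(C(=O)OC)c1ccccc1[C@@]4(C(=O)OC)CCN2CC[C@@H]3O
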